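(Readings and results were generated by integration on assumed constants, noise included.)

The target in the north-east flask reads a mean of 28.8% from 4.00 min to 8.00 min, and you must choose what to do to that flask at 10 min.

| setting | north-east | south | flask |
|---|---|---|---|
| substrate | 0.010 M | 0.0050 M | 0.010 M |
| partner | 1 equiv | 1 equiv | 1.00 equiv |
| free catalyst | 5 mol% | 5 mol% | 5 mol% |
| temperature | 25 °C | 31 °C | 25 °C |
| remark | the very flask that is asked about, followed so far | run made earlier |  |
| time |  |  | 10 min |

| run | time / min | target / % |
|---|---|---|
| north-east | 1.33 | 14 |
| north-east | 2.50 | 20 |
| north-east | 4.00 | 28 |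
| north-east | 5.00 | 27 |
| north-east | 6.00 | 31 |
| north-east | 8.00 | 29 |
| south | 1.33 | 9 |
| south | 2.50 | 8 |
| south | 4.00 | 12 |
| south | 5.00 | 16 |
| south | 6.00 | 17 |
| south | 8.00 | 17 |

(scatter of a reading: 1.5 percentage points)

- beta: at 10 min add partner, 50.0% of the amount charged, then wait 5.0 min
- gamma: at 10 min take out 90% of the target then present, then wait 5.0 min
- delta: at 10 min raise the temperature by 25 K, then wait 5.0 min
- theta: change nothing and wait 5.0 min more
- zeta: at 10 min add free catalyst, 100% of the amount charged, then wait 5.0 min

- target that was removed still counts
- the earlier runs were read with a standard deviation of 1.5 percentage points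
- reactions considered so far: substrate + free catalyst <-> free catalyst + open intermediate; free catalyst + open intermediate <-> catalyst intermediate; partner + catalyst intermediate -> free catalyst + target; partner + free catalyst -> spent catalyst
- additions bring no volume worth counting

* target, in percent of the substrate first charged, at 10 min
* which option adds most target ("none" when 2 percentage points or less is all one gets) (beta / gamma / delta / theta / zeta / none)
* target present, with what was taken out counted in, in percent of the substrate first charged, after delta
* target present, with what was taken out counted in, in percent of the substrate first charged, after theta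

At that mean, 71.2% of the substrate is not target. Even if you count the catalyst charge as partner lost, 66.2% of the partner remains, so neither reagent has run out in the north-east flask. Partner meets the catalyst in two ways: with catalyst intermediate it gives target and returns free catalyst, and with free catalyst it gives spent catalyst. The ratio of those two rates at one moment is the target made per catalyst lost. Over the north-east run, 28.8% on 5 mol% gives 5.75: this is N, the turnover number, the target at the stall per catalyst charged. The south run, read the same way, gives 3.33, less than N, at 0.0050 M and 31 °C, so you carry N at the north-east concentration and temperature.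

The ratio need not hold: each round starts from substrate, and a second dose of free catalyst meets the 71.2% of the charge that is not target, less than the first dose met. Scaling N down by that share, my reckoning for zeta is 20 percentage points, far more than the 2 points margin. The readings since 4.00 min stay between 27% and 31%, and I expect the other options to stay near the stall, so free catalyst is what you add.

The forecast gave 30% at 10 min, 30.5% after delta and 30.2% after theta, and chose zeta: “Only fresh catalyst restarts the reaction, probably adding 15–25 points.” Its 30% lies above the 28.8% mean of the readings.

The simulation gives 32.1% at 10 min, 32.4% after delta and 33.0% after theta. It picks zeta, which adds 22 points, against 0.84 points for theta.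

    substrate + free catalyst ⇌ free catalyst + open intermediate (K = 0.120, k = 65.0 L mol⁻¹ s⁻¹, Ea = 47.0 kJ mol⁻¹, ΔH = −32.0 kJ mol⁻¹)
    free catalyst + open intermediate ⇌ catalyst intermediate (K = 1800 L mol⁻¹, k = 130 L mol⁻¹ s⁻¹, Ea = 38.0 kJ mol⁻¹, ΔH = −51.0 kJ mol⁻¹)
    partner + catalyst intermediate → free catalyst + target (k = 17.0 L mol⁻¹ s⁻¹, Ea = 52.0 kJ mol⁻¹)
    partner + free catalyst → spent catalyst (k = 1.20 L mol⁻¹ s⁻¹, Ea = 56.0 kJ mol⁻¹)
    (constants at 25 °C)

In this flask, 32.1% on 5 mol% is 6.42 turnovers at 10 min, with 96.9% of the catalyst spent, and zeta's 22 points stands against my 20 points. Now take the neighbouring flask, charged with 8.5 mol% of free catalyst from the start and otherwise unchanged. N times that charge gives 48.9% of target. That flask gives 51.3% at 10 min, which is 6.04 turnovers, with 93.3% of its catalyst spent and 44% of its substrate left.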